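(The numbers of this flask are assumed; the flask was simulated.)

Beside this flask stands a neighbour with 6.0 mM of Q, and I want one quantity that serves both.

    Q + E → Q.E (k1 = 0.00358 M⁻¹ s⁻¹)
    E + L → E.L (k2 = 0.00191 M⁻¹ s⁻¹)
    Q.E + E.L ⇌ D (K3 = 217 M⁻¹, k3 = 0.158 M⁻¹ s⁻¹)
    G ⇌ L, rate k4*(csat - [L]) (k4 = 6.39 × 10⁻⁵ s⁻¹, csat = 2.5 mM)
Q 10 mM; E 11.0 mM; G 2.5 mM (held); time 3.0 d
- at the start none of L is dissolved
- run time (flask): 3.0 d
* share of the Q used up at 3.0 d
* D at 3.0 d, in percent of the Q charged
* Q.E at 3.0 d, in percent of the Q charged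

1. The puzzle in this flask: the step to D has a rate constant 44.1 times that of the step from Q to Q.E. Each D needs two E, which makes E the limiting reagent and allows D up to 55.0 % of the Q charged. Yet K3 is just 0.22 mM⁻¹.

2. The back reaction has a half-life of 0.264 h, far shorter than 3.0 d, so I treat the step to D as at equilibrium. Then D/Q.E = [E.L]/C, where C = 1/K3 = 4.61 mM is the crossing concentration, the [E.L] at which D equals Q.E. Speed drops out, and I need [E.L].

3. With L taken at 2.5 mM, the two paths use E equally when Q has fallen to k2·csat/k1 = 1.33 mM. I guess that Q stops about there, and if I count the whole 11.0 mM of E as used, that puts 2.33 mM of E into E.L and D together. That estimate is less than C, so in my reckoning Q.E stays ahead of D.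

4. Solving the equilibrium with these two pools gives D = 1.43 mM. My figures are therefore conv 86.7 %, y_P 14.3 % and y_I 72.4 %.

The forecast, “treating it as equilibrated”, gives conv 87 %, y_P 12.2 % and y_I 75 %, so its D is lower than mine.

The simulation gives conv 86.8 %, y_P 12.2 % and y_I 74.6 %. In this flask the step to D relaxes with a half-life of 0.0950 h, short against 3.0 d, and at 3.00 d E.L stands at 0.754 mM, below C, which makes [E.L]/C 0.164 against a D/Q.E of 0.164. In the neighbour with 6.0 mM of Q, E.L stands at 1.93 mM at 3.00 d, which makes [E.L]/C 0.419, and its D of 28.7 % over its Q.E of 68.4 % reads 0.420.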